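**Retrosynthetic overview**

1. The target is the O‑4 vanillate of a trans‑fused octahydroazulene triol. Late disconnections: the ester (vanillic acid), the C‑7 carbinol (from the C‑7 enone) and the C‑3 isopropyl group (Grignard addition to a cyclopentanone).
2. Key disconnection: the C‑8 methylene/C‑7 carbinol pair is cut out as vinyl‑Bpin. The C‑8a–C‑8 and C‑6–C‑7 bonds are made together in a nickel/photoredox radical‑relay [5+2] annulation of a monocyclic cyclopentanone that carries a tertiary trifluoroborate at C‑8a and a (Z)‑alkenyl iodide at C‑6.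
3. Enabling feature: in the seven‑membered ring a CH2–CH(OH) unit (C‑8, C‑7) lies between the quaternary, methyl‑bearing ring‑fusion carbon C‑8a (a tertiary‑radical site) and the vinylic C‑6 (an alkenyl–nickel site). The C‑7 oxygen is a latent C–B bond.
4. The annulation precursor comes from 3‑methylcyclopent‑2‑enone, B2pin2 and (Z)‑3‑iodobut‑2‑enal by one enantioselective conjugate borylation/aldol that sets C‑3a and C‑4. The boron‑bearing centre is a traceless stereo‑relay.
5. Ring order: the five‑membered ring is bought in; the seven‑membered ring is closed in the key step.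

Key step: step 6

Remark on numbering: azulene locants of the target are used throughout (C‑3 isopropyl carbinol, C‑3a ring‑fusion CH, C‑4 acyloxy carbon, C‑5=C‑6(Me), C‑7 carbinol, C‑8 CH2, C‑8a quaternary C–Me). β is the face of the C‑8a methyl group.

Remark on the chemistry (assumption): in step 3 the aldehyde is assumed to add to the enolate face opposite the pinacolboryl group. If the opposite face is preferred, the other ligand enantiomer is used, because the boron‑bearing centre is erased in step 6.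

**Route**

Step 1
Reactants: 1 but‑2‑yn‑1‑ol
Product: 3 (Z)‑3‑iodobut‑2‑en‑1‑ol, via cyclic vinylalanate 2 (not isolated)
Conditions: Red‑Al (NaAlH2(OCH2CH2OMe)2), THF, 0 °C to rt; EtOAc; then I2, THF, −78 to 0 °C
Reagents that add atoms: iodine, II
Why: trans‑hydroalumination of the propargylic alcohol through the cyclic alkoxy‑vinylalanate places aluminium on the distal alkyne carbon cis to the CH2O group, and iodinolysis with retention should give the (Z)‑iodide (Red‑Al reduction/iodination of a propargylic alcohol).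

Step 2
Reactants: 3 (Z)‑3‑iodobut‑2‑en‑1‑ol
Product: 4 (Z)‑3‑iodobut‑2‑enal
Conditions: activated MnO2 (excess), CH2Cl2, rt, used at once
Reagents that add atoms: none
Why: allylic alcohol oxidation with MnO2 should leave the alkenyl iodide and its geometry untouched.

Step 3
Reactants: 5 3‑methylcyclopent‑2‑en‑1‑one; 6 bis(pinacolato)diboron; 4 (Z)‑3‑iodobut‑2‑enal
Product: 8 (2S,3R)‑2‑[(1R,2Z)‑1‑hydroxy‑3‑iodobut‑2‑en‑1‑yl]‑3‑methyl‑3‑(4,4,5,5‑tetramethyl‑1,3,2‑dioxaborolan‑2‑yl)cyclopentan‑1‑one, via boron enolate 7 (not isolated)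
Conditions: CuPF6(MeCN)4 (10 mol %), QuinoxP* (12 mol %, the enantiomer that gives the 3R boronate), LiOtBu (15 mol %), 6 (1.0 equiv), DMSO, rt; then 4, THF, 0 °C; pH 7 buffer work‑up; diastereomers separated
Reagents that add atoms: none
Why: copper‑catalysed enantioselective conjugate borylation of the β‑methyl enone gives the enolate regiospecifically, and its aldol addition to 4 through a closed chair transition state (cyclic E‑enolate, anti) on the face opposite the boryl group should set C‑3a and C‑4 (conjugate borylation–aldol sequence).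

Step 4
Reactants: 8 aldol product
Product: 9 (2S,3R)‑2‑[(1R,2Z)‑1‑(tert‑butyldimethylsilyloxy)‑3‑iodobut‑2‑en‑1‑yl]‑3‑methyl‑3‑(4,4,5,5‑tetramethyl‑1,3,2‑dioxaborolan‑2‑yl)cyclopentan‑1‑one
Conditions: TBSOTf, 2,6‑lutidine, CH2Cl2, −78 °C
Reagents that add atoms: tert‑butyldimethylsilyl trifluoromethanesulfonate, CC(C)(C)[Si](C)(C)OS(=O)(=O)C(F)(F)F
Why: low‑temperature O‑silylation should block retro‑aldol and dehydration of the β‑hydroxy ketone without enolising the ketone.

Step 5
Reactants: 9 silyl ether boronate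
Product: 10 potassium trifluoro{(1R,2S)‑2‑[(1R,2Z)‑1‑(tert‑butyldimethylsilyloxy)‑3‑iodobut‑2‑en‑1‑yl]‑1‑methyl‑3‑oxocyclopentyl}borate
Conditions: aq. KHF2, MeOH, rt; acetone extraction
Reagents that add atoms: potassium hydrogen difluoride, [K+].[F-].F
Why: exchange of the pinacol ester for the trifluoroborate should proceed with retention and spare the alkyl silyl ether, ketone and alkenyl iodide.

Step 6
Reactants: 10 tertiary trifluoroborate; 11 vinylboronic acid pinacol ester
Product: 14 (3aS,4S,8aR)‑4‑[(tert‑butyldimethylsilyl)oxy]‑6,8a‑dimethyl‑7‑(4,4,5,5‑tetramethyl‑1,3,2‑dioxaborolan‑2‑yl)‑1,3a,4,7,8,8a‑hexahydroazulen‑3(2H)‑one (C‑7 epimers), via tertiary radical 12 (not isolated), via α‑boryl radical 13 (not isolated)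
Conditions: 11 (5 equiv), Ir[dF(CF3)ppy]2(bpy)PF6 (2 mol %), NiCl2(DME) (10 mol %), 4,4′‑di‑tert‑butyl‑2,2′‑bipyridine (12 mol %), DMA/dioxane, 0.01 M, blue LEDs, rt
Reagents that add atoms: none
Why: Proposed new method: a ring‑closing version of the nickel/photoredox three‑component 1,2‑alkyl–alkenylation of vinyl boronic esters, the closest known reaction being the intermolecular coupling of tertiary alkyltrifluoroborates, vinyl‑Bpin and aryl or alkenyl halides; here the radical precursor and the alkenyl iodide sit in the same molecule, so the two‑carbon unit is stitched in as C‑8/C‑7 of the ring. The excited trivalent iridium complex oxidises the trifluoroborate to the tertiary C‑8a radical 12, which adds to the CH2 terminus of 11 (C‑8a–C‑8 bond) to give the α‑boryl radical 13; nickel, after oxidative addition into the (Z)‑alkenyl C–I bond, captures 13, and reductive elimination forms the C‑6–C‑7 bond. The seven‑membered ring is thus closed by C(sp2)–C(sp3) reductive elimination from an eight‑membered nickelacycle (a formal [5+2] annulation), not by radical cyclisation. The quaternary C‑8a centre is set under substrate control, because 11 approaches the planar cyclopentyl radical anti to the bulky C‑3a side chain, which gives the trans ring fusion with the methyl group β; C‑7 is formed as a mixture that is not relied on and converges at the enone in step 9. The step needs Giese addition to outrun direct nickel capture of the tertiary radical (secured by the steric reluctance of tertiary radicals to couple at nickel and by excess 11) and ring closure to outrun intermolecular capture (secured by high dilution and by the (Z)‑geometry that holds C‑6 next to the new chain).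

Step 7
Reactants: 14 bicyclic allylic boronate
Product: 15 (3aS,4S,8aR)‑4‑[(tert‑butyldimethylsilyl)oxy]‑7‑hydroxy‑6,8a‑dimethyl‑1,3a,4,7,8,8a‑hexahydroazulen‑3(2H)‑one (C‑7 epimers)
Conditions: 30 % aq. H2O2, NaHCO3, THF/H2O, 0 °C
Reagents that add atoms: hydrogen peroxide, OO
Why: buffered peroxide oxidation of the C–B bond (retention) should give the allylic alcohols without epimerising C‑3a or eliminating the β‑silyloxy group.

Step 8
Reactants: 15 hydroxy ketone
Product: 16 (3R,3aS,4S,8aR)‑4‑[(tert‑butyldimethylsilyl)oxy]‑6,8a‑dimethyl‑3‑(propan‑2‑yl)‑1,2,3,3a,4,7,8,8a‑octahydroazulene‑3,7‑diol (C‑7 epimers)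
Conditions: iPrMgCl (4 equiv), LaCl3·2LiCl (1.5 equiv), THF, −20 to 0 °C
Reagents that add atoms: isopropylmagnesium chloride, CC(C)[Mg]Cl
Why: lanthanum‑promoted Grignard 1,2‑addition suppresses enolisation and β‑hydride reduction, and attack on the cyclopentanone from the α‑face, anti to the angular methyl group, should give the 3β‑alcohol.

Step 9
Reactants: 16 diol
Product: 17 (3R,3aS,4S,8aR)‑4‑[(tert‑butyldimethylsilyl)oxy]‑3‑hydroxy‑6,8a‑dimethyl‑3‑(propan‑2‑yl)‑2,3,3a,4,8,8a‑hexahydroazulen‑7(1H)‑one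
Conditions: activated MnO2 (excess), CH2Cl2, rt
Reagents that add atoms: none
Why: selective oxidation of the secondary allylic alcohol should merge both C‑7 epimers into one enone and leave the tertiary alcohol alone.

Step 10
Reactants: 17 silyloxy enone
Product: 18 (3R,3aS,4S,8aR)‑3,4‑dihydroxy‑6,8a‑dimethyl‑3‑(propan‑2‑yl)‑2,3,3a,4,8,8a‑hexahydroazulen‑7(1H)‑one
Conditions: HF·pyridine, pyridine/THF, 0 °C to rt
Reagents that add atoms: none
Why: buffered acidic fluoride desilylation avoids the base‑mediated isomerisation of the γ‑hydroxy enone and should free only the C‑4 hydroxyl.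

Step 11
Reactants: 19 vanillic acid
Product: 21 4‑[(tert‑butyldimethylsilyl)oxy]‑3‑methoxybenzoic acid, via bis‑silylated vanillate 20 (not isolated)
Conditions: TBSCl (2.5 equiv), imidazole, DMF, rt; then AcOH/THF/H2O, rt
Reagents that add atoms: tert‑butyldimethylsilyl chloride, CC(C)(C)[Si](C)(C)Cl
Why: exhaustive silylation followed by selective hydrolysis of the labile silyl ester should give the phenol‑protected acid.

Step 12
Reactants: 18 diol enone; 21 protected vanillic acid
Product: 22 (3R,3aS,4S,8aR)‑3‑hydroxy‑6,8a‑dimethyl‑7‑oxo‑3‑(propan‑2‑yl)‑1,2,3,3a,4,7,8,8a‑octahydroazulen‑4‑yl 4‑[(tert‑butyldimethylsilyl)oxy]‑3‑methoxybenzoate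
Conditions: EDC·HCl, DMAP, CH2Cl2, rt
Reagents that add atoms: none
Why: Steglich esterification should acylate the only secondary hydroxyl with retention at C‑4, the tertiary alcohol being inert.

Step 13
Reactants: 22 keto ester
Product: 23 (3R,3aS,4S,7R,8aR)‑3,7‑dihydroxy‑6,8a‑dimethyl‑3‑(propan‑2‑yl)‑1,2,3,3a,4,7,8,8a‑octahydroazulen‑4‑yl 4‑[(tert‑butyldimethylsilyl)oxy]‑3‑methoxybenzoate
Conditions: NaBH4, CeCl3·7H2O, MeOH, −78 °C
Reagents that add atoms: none
Why: Luche 1,2‑reduction of the enone, with hydride delivered from the α‑face anti to the angular methyl group that stands 1,3 to C‑7, should give the 7β‑alcohol and spare the ester.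

Step 14
Reactants: 23 silyl‑protected target
Product: 24 (3R,3aS,4S,7R,8aR)‑3,7‑dihydroxy‑6,8a‑dimethyl‑3‑(propan‑2‑yl)‑1,2,3,3a,4,7,8,8a‑octahydroazulen‑4‑yl 4‑hydroxy‑3‑methoxybenzoate (target)
Conditions: KHF2, MeOH, rt
Reagents that add atoms: none
Why: KHF2 cleaves aryl silyl ethers selectively under near‑neutral conditions, so the allylic ester and the allylic alcohol should survive.

**Compound list**

1 | but‑2‑yn‑1‑ol | CC#CCO | starting material
2 | sodium cyclic alkoxy‑vinylalanate (3‑methyl‑2,5‑dihydro‑1,2‑oxaaluminole ate complex with two 2‑methoxyethoxy ligands) | CC1=CCO[Al-]1(OCCOC)OCCOC.[Na+] | intermediate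
3 | (Z)‑3‑iodobut‑2‑en‑1‑ol | C/C(I)=C/CO | intermediate
4 | (Z)‑3‑iodobut‑2‑enal | C/C(I)=C/C=O | intermediate
5 | 3‑methylcyclopent‑2‑en‑1‑one | CC1=CC(=O)CC1 | starting material
6 | bis(pinacolato)diboron | CC1(C)OB(OC1(C)C)B1OC(C)(C)C(C)(C)O1 | starting material
7 | pinacolboron enolate of (R)‑3‑methyl‑3‑(pinacolboryl)cyclopentanone | C[C@]1(B2OC(C)(C)C(C)(C)O2)CCC(OB2OC(C)(C)C(C)(C)O2)=C1 | intermediate
8 | (2S,3R)‑2‑[(1R,2Z)‑1‑hydroxy‑3‑iodobut‑2‑en‑1‑yl]‑3‑methyl‑3‑(4,4,5,5‑tetramethyl‑1,3,2‑dioxaborolan‑2‑yl)cyclopentan‑1‑one | C/C(I)=C/[C@H](O)[C@H]1C(=O)CC[C@]1(C)B2OC(C)(C)C(C)(C)O2 | intermediate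
9 | tert‑butyldimethylsilyl ether of 8 | C/C(I)=C/[C@H](O[Si](C)(C)C(C)(C)C)[C@H]1C(=O)CC[C@]1(C)B2OC(C)(C)C(C)(C)O2 | intermediate
10 | potassium trifluoroborate from 9 | C/C(I)=C/[C@H](O[Si](C)(C)C(C)(C)C)[C@H]1C(=O)CC[C@]1(C)[B-](F)(F)F.[K+] | intermediate
11 | vinylboronic acid pinacol ester | C=CB1OC(C)(C)C(C)(C)O1 | starting material
12 | tertiary cyclopentyl radical from 10 | C/C(I)=C/[C@H](O[Si](C)(C)C(C)(C)C)[C@H]1C(=O)CC[C]1C | intermediate
13 | α‑boryl radical, adduct of 12 to 11 | C/C(I)=C/[C@H](O[Si](C)(C)C(C)(C)C)[C@H]1C(=O)CC[C@]1(C)C[CH]B2OC(C)(C)C(C)(C)O2 | intermediate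
14 | (3aS,4S,8aR)‑4‑silyloxy‑6,8a‑dimethyl‑7‑(pinacolboryl)hexahydroazulen‑3‑one, trans‑fused, C‑7 epimers | CC(C)(C)[Si](C)(C)O[C@H]1C=C(C)C(B2OC(C)(C)C(C)(C)O2)C[C@@]3(C)CCC(=O)[C@H]13 | intermediate
15 | (3aS,4S,8aR)‑4‑silyloxy‑7‑hydroxy‑6,8a‑dimethylhexahydroazulen‑3‑one, C‑7 epimers | CC(C)(C)[Si](C)(C)O[C@H]1C=C(C)C(O)C[C@@]3(C)CCC(=O)[C@H]13 | intermediate
16 | (3R,3aS,4S,8aR)‑4‑silyloxy‑3‑isopropyl‑6,8a‑dimethyloctahydroazulene‑3,7‑diol, C‑7 epimers | CC(C)(C)[Si](C)(C)O[C@H]1C=C(C)C(O)C[C@@]3(C)CC[C@@](O)(C(C)C)[C@H]13 | intermediate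
17 | (3R,3aS,4S,8aR)‑4‑silyloxy‑3‑hydroxy‑3‑isopropyl‑6,8a‑dimethylhexahydroazulen‑7‑one | CC(C)(C)[Si](C)(C)O[C@H]1C=C(C)C(=O)C[C@@]3(C)CC[C@@](O)(C(C)C)[C@H]13 | intermediate
18 | (3R,3aS,4S,8aR)‑3,4‑dihydroxy‑3‑isopropyl‑6,8a‑dimethylhexahydroazulen‑7‑one | O[C@H]1C=C(C)C(=O)C[C@@]3(C)CC[C@@](O)(C(C)C)[C@H]13 | intermediate
19 | vanillic acid | COc1cc(C(=O)O)ccc1O | starting material
20 | tert‑butyldimethylsilyl 4‑(tert‑butyldimethylsilyloxy)‑3‑methoxybenzoate | COc1cc(C(=O)O[Si](C)(C)C(C)(C)C)ccc1O[Si](C)(C)C(C)(C)C | intermediate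
21 | 4‑(tert‑butyldimethylsilyloxy)‑3‑methoxybenzoic acid | COc1cc(C(=O)O)ccc1O[Si](C)(C)C(C)(C)C | intermediate
22 | C‑4 ester of 18 with 21 (7‑oxo) | COc1cc(C(=O)O[C@H]2C=C(C)C(=O)C[C@@]3(C)CC[C@@](O)(C(C)C)[C@H]23)ccc1O[Si](C)(C)C(C)(C)C | intermediate
23 | phenol‑silylated target (7β‑OH) | COc1cc(C(=O)O[C@H]2C=C(C)[C@H](O)C[C@@]3(C)CC[C@@](O)(C(C)C)[C@H]23)ccc1O[Si](C)(C)C(C)(C)C | intermediate
24 | CNP0189996.3 | COc1cc(C(=O)O[C@H]2C=C(C)[C@H](O)C[C@@]3(C)CC[C@@](O)(C(C)C)[C@H]23)ccc1O | target

**Step count**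

Total steps: 14. Longest linear sequence: 13 (steps 1–10 and 12–14).

**Steps most likely to fail**

Step 6 (proposed new method). What may go wrong: the tertiary radical or the α‑boryl radical is captured by nickel on another molecule (oligomerisation), the tertiary radical couples directly with the alkenyl–nickel unit without taking up the two‑carbon unit, or the α‑boryl radical cyclises in a 6‑exo mode onto the alkene. Fallback by known chemistry, setting out from 10: photoredox Giese addition to 11 without nickel (same iridium photocatalyst, aqueous acetone as proton source) should give the homologated boronic ester F1, with the same anti approach setting C‑8a. Peroxide oxidation gives the primary alcohol F2 and DMP oxidation the aldehyde F3. An intramolecular Nozaki–Hiyama–Kishi reaction (CrCl2, catalytic NiCl2, DMSO/THF, high dilution) then closes the seven‑membered ring at C‑6–C‑7 and comes back to the route at 15.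

Step 3. What may go wrong: loose transition‑state organisation of the pinacolboron enolate gives poor anti/syn and facial selectivity, and residual boryl–copper adds to the iodo‑enal. Fallback, setting out from 7: the enolate is intercepted in the flask with TMSCl/Et3N and isolated as the silyl enol ether F4, free of copper. Boron–silicon exchange with Bu2BOTf (CH2Cl2, −78 °C) gives the dibutylboron enolate F5, which reacts with 4 through a tight chair transition state. Non‑oxidative work‑up returns the route at 8.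

Step 8. What may go wrong: β‑hydride reduction and enolisation of the hindered cyclopentanone by the branched Grignard reagent, with loss of the C‑3a configuration. Fallback, setting out from 15: addition of isopropenylmagnesium bromide/CeCl3 (an sp2 nucleophile without β‑hydrogen, delivered as a weakly basic organocerium) gives the isopropenyl carbinol F6. Chemoselective hydrogenation of the 1,1‑disubstituted alkene (RhCl(PPh3)3, H2, benzene) comes back to the route at 16.

**Further compounds**

F1 | step 6 | (2S,3S)‑2‑[(1R,2Z)‑1‑(tert‑butyldimethylsilyloxy)‑3‑iodobut‑2‑en‑1‑yl]‑3‑methyl‑3‑[2‑(pinacolboryl)ethyl]cyclopentan‑1‑one | C/C(I)=C/[C@H](O[Si](C)(C)C(C)(C)C)[C@H]1C(=O)CC[C@]1(C)CCB2OC(C)(C)C(C)(C)O2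
F2 | step 6 | corresponding 3‑(2‑hydroxyethyl) ketone | C/C(I)=C/[C@H](O[Si](C)(C)C(C)(C)C)[C@H]1C(=O)CC[C@]1(C)CCO
F3 | step 6 | corresponding 3‑(2‑oxoethyl) ketone (aldehyde) | C/C(I)=C/[C@H](O[Si](C)(C)C(C)(C)C)[C@H]1C(=O)CC[C@]1(C)CC=O
F4 | step 3 | trimethylsilyl enol ether of (R)‑3‑methyl‑3‑(pinacolboryl)cyclopentanone | C[C@]1(B2OC(C)(C)C(C)(C)O2)CCC(O[Si](C)(C)C)=C1
F5 | step 3 | dibutylboron enolate of (R)‑3‑methyl‑3‑(pinacolboryl)cyclopentanone | C[C@]1(B2OC(C)(C)C(C)(C)O2)CCC(OB(CCCC)CCCC)=C1
F6 | step 8 | (3S,3aS,4S,8aR)‑4‑silyloxy‑6,8a‑dimethyl‑3‑(prop‑1‑en‑2‑yl)octahydroazulene‑3,7‑diol, C‑7 epimers | CC(C)(C)[Si](C)(C)O[C@H]1C=C(C)C(O)C[C@@]3(C)CC[C@@](O)(C(C)=C)[C@H]13
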